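**Strategy.** The ten-membered ring is closed at C1–C2 by an intramolecular Hosomi–Sakurai reaction of the C2 aldehyde with a 3-silylcyclohexa-1,4-diene. The step exploits the hidden mirror symmetry of six-membered ring A: C1 and C11 both carry a methyl group and flank C10, and C13 lies on the mirror plane. The C7 lactone stereocentre, set by catalysis, chooses one enantiotopic allylsilane arm, so C10, quaternary C1 and carbinol C2 arise in one operation; the C11=C12–C13=C14 diene left behind is then oxidised to the 14-acetoxy enone. The precursor is a butenolide built from a Birch-derived dienylsilane, a neryl acetate-derived propargylic alcohol and carbon dioxide.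

Key step: step 11

Remark (numbering used throughout): C1 quaternary carbon; C2 acyloxy carbon; C3, C4 methylenes; C5=C6 alkene (C16 methyl on C5); C7 lactone O–CH; C8=C17 butenolide alkene (C18 methyl on C17, C19 lactone carbonyl); C9 methylene; C10 ring-fusion CH; C11 (C20 methyl), C12, C13, C14 complete ring A with C1 and C10; C15 methyl on C1.
Remark (assumption): compounds 1, 6 and 11 are bought.
Remark (assumption): (S,S)-ProPhenol is taken to deliver the propynyl group to the Si face of enal 10 (4R product); if the sense is the opposite one, the (R,R) ligand is used and nothing else changes.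

**Step 1**
Reactants: 1 4-bromo-2,6-dimethylbenzoic acid
Product: 2 2,6-dimethyl-4-(trimethylsilyl)benzoic acid
Conditions: n-BuLi (2.2 equiv), THF, −78 °C; Me3SiCl (2.5 equiv), −78 °C → rt; aq. HCl work-up
Reagents that add atoms: chlorotrimethylsilane, C[Si](C)(C)Cl
Why: Bromine–lithium exchange on the lithium carboxylate (the two ortho methyl groups shield the carboxylate from the aryllithium) followed by C-silylation; the silyl ester formed alongside is cleaved on work-up.

**Step 2**
Reactants: 2 2,6-dimethyl-4-(trimethylsilyl)benzoic acid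
Product: 3 cis-2,6-dimethyl-4-(trimethylsilyl)cyclohexa-2,5-diene-1-carboxylic acid (CO2H and SiMe3 on the same ring face; achiral)
Conditions: Li (2.5 equiv), NH3(l)/THF, −78 °C; then solid NH4Cl
Reagents that add atoms: none
Why: Birch reduction in which carboxylate and silyl group both stabilise charge at their ipso carbons, so that C10 and C13 become sp3 and both methyl groups stay on the alkenes; the enolate dianion should be protonated at C10 anti to the pseudoaxial C13–SiMe3 group, which places CO2H and silicon cis, any trans isomer being removed by crystallisation.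

**Step 3**
Reactants: 3 cis-2,6-dimethyl-4-(trimethylsilyl)cyclohexa-2,5-diene-1-carboxylic acid
Product: 4 [cis-2,6-dimethyl-4-(trimethylsilyl)cyclohexa-2,5-dien-1-yl]methanol
Conditions: LiAlH4, THF, 0 °C → rt; Fieser work-up
Reagents that add atoms: none
Why: Hydride reduction of the carboxylic acid, to which the skipped diene and the allylsilane are inert and which gives no chance for base-induced conjugation because the carboxylate is reduced directly.

**Step 4**
Reactants: 4 [cis-2,6-dimethyl-4-(trimethylsilyl)cyclohexa-2,5-dien-1-yl]methanol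
Product: 5 [cis-4-(bromomethyl)-3,5-dimethylcyclohexa-2,5-dien-1-yl]trimethylsilane
Conditions: CBr4, PPh3, 2,6-lutidine, CH2Cl2, 0 °C
Reagents that add atoms: tetrabromomethane, BrC(Br)(Br)Br
Why: Appel bromination of the primary alcohol under buffered conditions so that the acid-labile allylsilane is not protodesilylated.

**Step 5**
Reactants: 6 neryl acetate, (2Z)-3,7-dimethylocta-2,6-dien-1-yl acetate
Product: 7 (2Z)-3-methyl-6-oxohex-2-en-1-yl acetate
Conditions: O3 (1.0 equiv), CH2Cl2, pyridine (cat.), −78 °C; Me2S, −78 °C → rt
Reagents that add atoms: ozone, [O-][O+]=O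
Why: Chemoselective ozonolysis, the remote trisubstituted alkene being far more electron-rich than the alkene that carries the allylic acetate, so that one equivalent of ozone cleaves it alone and the Z geometry is untouched.

**Step 6**
Reactants: 7 (2Z)-3-methyl-6-oxohex-2-en-1-yl acetate
Product: 9 (2Z)-6,6-dimethoxy-3-methylhex-2-en-1-ol, via acetal acetate 8 (not isolated)
Conditions: HC(OMe)3, MeOH, PPTS (cat.), rt; then K2CO3, rt
Reagents that add atoms: trimethyl orthoformate, COC(OC)OC; methanol, CO
Why: Acid-catalysed acetalisation of the aldehyde followed in the same flask by base-catalysed transesterification (methanolysis) of the acetate.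

**Step 7**
Reactants: 9 (2Z)-6,6-dimethoxy-3-methylhex-2-en-1-ol
Product: 10 (2Z)-6,6-dimethoxy-3-methylhex-2-enal
Conditions: TEMPO (10 mol%), PhI(OAc)2 (1.1 equiv), CH2Cl2, rt
Reagents that add atoms: none
Why: TEMPO/PhI(OAc)2 oxidation of the allylic alcohol to the enal, a method that leaves Z-configured trisubstituted enals unisomerised and dimethyl acetals intact.

**Step 8**
Reactants: 10 (2Z)-6,6-dimethoxy-3-methylhex-2-enal; 11 propyne
Product: 12 (4R,5Z)-9,9-dimethoxy-6-methylnon-5-en-2-yn-4-ol
Conditions: propyne (3 equiv), Me2Zn (3 equiv), (S,S)-ProPhenol (10 mol%), Ph3P=O (20 mol%), toluene, 0 °C; aq. NH4Cl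
Reagents that add atoms: none
Why: Zinc–ProPhenol-catalysed asymmetric alkynylation of the enal, which sets C7 (the only stereocentre made by a catalyst) by reagent-controlled addition of the propynylzinc species to one aldehyde face.

**Step 9**
Reactants: 5 [cis-4-(bromomethyl)-3,5-dimethylcyclohexa-2,5-dien-1-yl]trimethylsilane; 12 (4R,5Z)-9,9-dimethoxy-6-methylnon-5-en-2-yn-4-ol
Product: 15 (5R)-5-[(1Z)-5,5-dimethoxy-2-methylpent-1-en-1-yl]-3-methyl-4-{[cis-2,6-dimethyl-4-(trimethylsilyl)cyclohexa-2,5-dien-1-yl]methyl}furan-2(5H)-one, via Grignard reagent 13 (not isolated), via hydroxy acid 14 (not isolated)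
Conditions: 5: Mg, THF, rt; 12: i-PrMgCl (1.0 equiv), THF, 0 °C; combine, CuI (20 mol%), 0 → 40 °C; CO2 (1 atm), −20 °C → rt; aq. citric acid
Reagents that add atoms: carbon dioxide, O=C=O
Why: Copper-catalysed anti-carbomagnesiation of the propargylic magnesium alkoxide, in which the alkyl group adds to the alkyne carbon next to the carbinol (C8) and magnesium to C17 within a five-membered chelate, so that carboxylation places the acid cis to the C7 oxygen and lactonisation on acidification gives the butenolide with C7 unchanged.

**Step 10**
Reactants: 15 butenolide acetal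
Product: 16 (4Z)-4-methyl-5-[(2R)-4-methyl-5-oxo-3-{[cis-2,6-dimethyl-4-(trimethylsilyl)cyclohexa-2,5-dien-1-yl]methyl}-2,5-dihydrofuran-2-yl]pent-4-enal
Conditions: PPTS (cat.), acetone/H2O (10:1), 45 °C
Reagents that add atoms: water, O
Why: Mild acid-catalysed acetal hydrolysis with an acid too weak to protodesilylate the allylsilane or to ionise the allylic lactone.

**Step 11**
Reactants: 16 silyl dienyl aldehyde
Product: 17 (1R,2S,5Z,7R,10R)-dienol: ten-membered ring closed, C2–OH, ring A a C11=C12–C13=C14 diene, C15 methyl cis to C9 on ring A, 7,19-lactone retained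
Conditions: BF3·OEt2 (2 equiv), 2,6-di-tert-butylpyridine (0.5 equiv), CH2Cl2 (1 mM, syringe-pump addition of 16), −78 → −40 °C; aq. NaHCO3
Reagents that add atoms: none
Why: BF3 activates the aldehyde and the allylsilane C13(SiMe3)–C14=C1 attacks it through its γ carbon C1 (SE2′), the β-silyl cation losing the silyl group to leave the C13=C14 alkene conjugated with C11=C12; this is an intramolecular Hosomi–Sakurai reaction, the closest precedents being Lewis-acid-mediated allylsilane and allylstannane ring closures onto aldehydes and the γ-selective carbonyl additions of cyclohexa-2,5-dienyl metal reagents. Ring B (ten-membered, C1–C10) is closed in a 10-exo-trig sense at both partners, the carbonyl oxygen and the shifted alkene ending outside the new ring. C1 is set by the anti SE2′ rule: C2 enters opposite to the C13–Si bond, and as silicon is cis to the C9 methylene the new bond is trans to C9 (trans ring fusion, C15 cis to C9). C10 becomes a stereocentre through the choice between the enantiotopic arms C1=C14 and C11=C12, which is relayed from C7: the planar butenolide fixes the C6–C7–C8–C9 torsion of the 7R tether near +60°, allylic strain against C18 and the need to close the ring hold C10 and C6 on the same lactone face, and with C8 antiperiplanar to the reacting arm only the arm that becomes C1 is expected to offer its anti-silyl face to C2 with same-sign gauche torsions around the ring fusion; this argument is qualitative and untested. C2 is set by a synclinal transition state with the carbonyl oxygen over the allyl unit and C3 antiperiplanar to C14, the arrangement that maps onto a gauche C10–C1–C2–C3 torsion and gives 2S. The step needs γ-regioselectivity (β-silicon effect), arm and face selectivity (C7 and the cis silane) and C–C bond formation that outruns hydride transfer from the bis-allylic C–H bonds and oligomerisation, for which BF3 at low temperature, a hindered base and high dilution are chosen.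

**Step 12**
Reactants: 17 dienol
Product: 18 2-propanoate of 17
Conditions: (EtCO)2O, Et3N, DMAP (cat.), CH2Cl2, 0 °C → rt
Reagents that add atoms: propanoic anhydride, CCC(=O)OC(=O)CC
Why: DMAP-catalysed acylation of the hindered secondary alcohol, which touches no stereocentre.

**Step 13**
Reactants: 18 diene propanoate
Product: 20 cis-11,14-diol: 18 with a tertiary C11–OH and a secondary C14–OH both on the ring-A face opposite to the C15 methyl and a C12=C13 alkene, via endoperoxide 19 (not isolated)
Conditions: O2, visible light, tetraphenylporphyrin (cat.), CH2Cl2, −30 °C; then thiourea, MeOH, rt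
Reagents that add atoms: dioxygen, O=O
Why: [4+2] cycloaddition of singlet oxygen to the cisoid C11=C12–C13=C14 diene from the face anti to the pseudoaxial C15 methyl group, which sets the C14–O bond on the required face, followed by thiourea reduction of the O–O bond to the cis-enediol; the diene should react faster than the isolated C5=C6 alkene.

**Step 14**
Reactants: 20 cis-11,14-diol
Product: 21 14-acetate of 20 (tertiary C11–OH free)
Conditions: Ac2O, pyridine, DMAP (cat.), CH2Cl2, 0 °C
Reagents that add atoms: acetic anhydride, CC(=O)OC(C)=O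
Why: Chemoselective DMAP-catalysed acetylation of the secondary C14 hydroxyl, the tertiary allylic C11 hydroxyl being far slower to acylate.

**Step 15**
Reactants: 21 tertiary allylic alcohol acetate
Product: 22 target, (1R,2S,5Z,7R,10R,14S)-14-acetoxy-13-oxo-2-propanoyloxy-5,8(17),11-triene 7,19-lactone (CNP0109273.3)
Conditions: pyridinium chlorochromate (C5H5NH[CrO3Cl], 3 equiv), NaOAc, 4 Å molecular sieves, CH2Cl2, rt
Reagents that add atoms: pyridinium chlorochromate, [O-][Cr](=O)(=O)Cl.c1cc[nH+]cc1
Why: Dauben–Babler oxidative transposition, in which the chromate ester of the tertiary allylic alcohol undergoes a [3,3] shift to C13 and is oxidised to the ketone, giving the C11=C12–C13=O enone without touching the esters or the C14 stereocentre.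

**Compound list**

1 | 4-bromo-2,6-dimethylbenzoic acid | Cc1cc(Br)cc(C)c1C(=O)O | starting material
2 | 2,6-dimethyl-4-(trimethylsilyl)benzoic acid | Cc1cc(cc(C)c1C(=O)O)[Si](C)(C)C | intermediate
3 | cis-2,6-dimethyl-4-(trimethylsilyl)cyclohexa-2,5-diene-1-carboxylic acid | OC(=O)[C@H]1C(C)=C[C@@H]([Si](C)(C)C)C=C1C | intermediate
4 | [cis-2,6-dimethyl-4-(trimethylsilyl)cyclohexa-2,5-dien-1-yl]methanol | OC[C@H]1C(C)=C[C@@H]([Si](C)(C)C)C=C1C | intermediate
5 | [cis-4-(bromomethyl)-3,5-dimethylcyclohexa-2,5-dien-1-yl]trimethylsilane | BrC[C@H]1C(C)=C[C@@H]([Si](C)(C)C)C=C1C | intermediate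
6 | neryl acetate, (2Z)-3,7-dimethylocta-2,6-dien-1-yl acetate | CC(=O)OC/C=C(C)\CCC=C(C)C | starting material
7 | (2Z)-3-methyl-6-oxohex-2-en-1-yl acetate | CC(=O)OC/C=C(C)\CCC=O | intermediate
8 | (2Z)-6,6-dimethoxy-3-methylhex-2-en-1-yl acetate (formed in the flask) | CC(=O)OC/C=C(C)\CCC(OC)OC | intermediate
9 | (2Z)-6,6-dimethoxy-3-methylhex-2-en-1-ol | OC/C=C(C)\CCC(OC)OC | intermediate
10 | (2Z)-6,6-dimethoxy-3-methylhex-2-enal | O=C/C=C(C)\CCC(OC)OC | intermediate
11 | propyne | CC#C | starting material
12 | (4R,5Z)-9,9-dimethoxy-6-methylnon-5-en-2-yn-4-ol | COC(OC)CC/C(C)=C\[C@@H](O)C#CC | intermediate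
13 | {[cis-2,6-dimethyl-4-(trimethylsilyl)cyclohexa-2,5-dien-1-yl]methyl}magnesium bromide (formed in the flask) | Br[Mg]C[C@H]1C(C)=C[C@@H]([Si](C)(C)C)C=C1C | intermediate
14 | (2Z,4R,5Z)-4-hydroxy-9,9-dimethoxy-2,6-dimethyl-3-{[cis-2,6-dimethyl-4-(trimethylsilyl)cyclohexa-2,5-dien-1-yl]methyl}nona-2,5-dienoic acid (formed in the flask) | COC(OC)CC/C(C)=C\[C@@H](O)/C(C[C@H]1C(C)=C[C@@H]([Si](C)(C)C)C=C1C)=C(/C)C(=O)O | intermediate
15 | (5R)-5-[(1Z)-5,5-dimethoxy-2-methylpent-1-en-1-yl]-3-methyl-4-{[cis-2,6-dimethyl-4-(trimethylsilyl)cyclohexa-2,5-dien-1-yl]methyl}furan-2(5H)-one | COC(OC)CC/C(C)=C\[C@H]1OC(=O)C(C)=C1C[C@H]2C(C)=C[C@@H]([Si](C)(C)C)C=C2C | intermediate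
16 | (4Z)-4-methyl-5-[(2R)-4-methyl-5-oxo-3-{[cis-2,6-dimethyl-4-(trimethylsilyl)cyclohexa-2,5-dien-1-yl]methyl}-2,5-dihydrofuran-2-yl]pent-4-enal | O=CCC/C(C)=C\[C@H]1OC(=O)C(C)=C1C[C@H]2C(C)=C[C@@H]([Si](C)(C)C)C=C2C | intermediate
17 | (1R,2S,5Z,7R,10R)-dienol, ring B closed, C2–OH, ring A a C11=C12–C13=C14 diene | O[C@H]1CC/C(C)=C\[C@H]2OC(=O)C(C)=C2C[C@@H]2C(C)=CC=C[C@@]12C | intermediate
18 | 2-propanoate of 17 | CCC(=O)O[C@H]1CC/C(C)=C\[C@H]2OC(=O)C(C)=C2C[C@@H]2C(C)=CC=C[C@@]12C | intermediate
19 | 11,14-endoperoxide of 18, peroxide bridge on the ring-A face opposite to C15 (formed in the flask) | CCC(=O)O[C@H]1CC/C(C)=C\[C@H]2OC(=O)C(C)=C2C[C@@H]2[C@]3(C)C=C[C@@H](OO3)[C@@]12C | intermediate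
20 | cis-11,14-diol, both hydroxyls on the ring-A face opposite to C15, C12=C13 alkene | CCC(=O)O[C@H]1CC/C(C)=C\[C@H]2OC(=O)C(C)=C2C[C@@H]2[C@@](C)(O)C=C[C@@H](O)[C@@]12C | intermediate
21 | 14-acetate of 20 | CCC(=O)O[C@H]1CC/C(C)=C\[C@H]2OC(=O)C(C)=C2C[C@@H]2[C@@](C)(O)C=C[C@@H](OC(C)=O)[C@@]12C | intermediate
22 | target CNP0109273.3, (1R,2S,5Z,7R,10R,14S) | CCC(=O)O[C@H]1CC/C(C)=C\[C@H]2OC(=O)C(C)=C2C[C@@H]2C(C)=CC(=O)[C@@H](OC(C)=O)[C@@]12C | target

**Step count.** Total: 15 steps. Longest linear sequence: 11 steps (6 → 22 through steps 5–15; the ring-fragment branch 1 → 22 through steps 1–4 and 9–15 is equally long).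

**Steps most likely to fail**

Step 11. The open transition state may not discriminate the two faces of the aldehyde, so that the C2 carbinol forms mainly with the wrong configuration while the C1 face stays fixed by silicon. The choice of diene arm rests on a qualitative conformational argument only and should be checked by a conformational search before the route is committed; the fallback below does not repair a wrong arm. Fallback: C2 is then set by substitution instead of by the cyclization. The same ring closure of 16 is allowed to give the C2-epimeric dienol F1. A Mitsunobu reaction with 4-nitrobenzoic acid (PPh3, DIAD, toluene) inverts C2 and gives the 4-nitrobenzoate F2. Methanolysis (K2CO3, MeOH, 0 °C) releases the alcohol and comes back to the route at 17.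

Step 9. The β-branched alkylmagnesium reagent may add too slowly to the internal alkyne, the alkyne may be reduced instead, or the homoallylic Grignard reagent may undergo a 1,2-vinyl shift (ring enlargement) during the long reaction time. Fallback: the ring fragment is delivered by conjugate addition to an alkynoate instead of by carbomagnesiation. Enal 10 is alkynylated with methyl propiolate (Me2Zn, the same ProPhenol ligand) to methyl (4R,5Z)-4-hydroxy-9,9-dimethoxy-6-methylnon-5-en-2-ynoate F3. Its magnesium alkoxide (i-PrMgCl) takes up the organocopper reagent made from 13 and CuBr·SMe2 at −78 °C by syn addition (alkyl to C8, copper to C17). The alkenylcopper is methylated with iodomethane/HMPA with retention, and acidic work-up lactonises the cis hydroxy ester, coming back to the route at 15.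

Step 13. Singlet oxygen may react in an ene mode at the C5=C6 alkene or at the allylic hydrogens of the diene, or add to the wrong diene face. Fallback: the oxygens are introduced by peracid and palladium chemistry instead. Epoxidation of 18 at the more substituted diene alkene C11=C12 (mCPBA, NaHCO3, CH2Cl2, −20 °C) from the face anti to C15 gives the 11,12-epoxide of 18, F4. Pd(PPh3)4 (zerovalent palladium, catalytic) with acetic acid in THF opens the vinyl epoxide through the π-allyl complex with net syn 1,4-addition, placing the acetate at C14 cis to the tertiary C11 hydroxyl, and comes back to the route at 21.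

**Further compounds**

F1 | step 11 | C2-epimer of 17, (1R,2R,5Z,7R,10R)-dienol | O[C@@H]1CC/C(C)=C\[C@H]2OC(=O)C(C)=C2C[C@@H]2C(C)=CC=C[C@@]12C
F2 | step 11 | 4-nitrobenzoate of 17 (2S, inverted) | O=C(O[C@H]1CC/C(C)=C\[C@H]2OC(=O)C(C)=C2C[C@@H]2C(C)=CC=C[C@@]12C)c1ccc(cc1)[N+](=O)[O-]
F3 | step 9 | methyl (4R,5Z)-4-hydroxy-9,9-dimethoxy-6-methylnon-5-en-2-ynoate | COC(OC)CC/C(C)=C\[C@@H](O)C#CC(=O)OC
F4 | step 13 | 11,12-epoxide of 18, epoxide oxygen on the ring-A face opposite to C15 | CCC(=O)O[C@H]1CC/C(C)=C\[C@H]2OC(=O)C(C)=C2C[C@@H]2[C@@]3(C)O[C@H]3C=C[C@@]12C
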